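**Retrosynthetic overview**

1. Feature: quaternary C14 is allylic to the C12=C13 alkene of cyclopentene ring E and is bonded to quaternary C20, which carries C19 (the lactone OCH2). C19–C20–C14–C13=C12 is therefore a γ,δ-unsaturated acid, the retron of an ester-enolate Claisen rearrangement.
2. Key disconnection C14–C20: ring-contracting Ireland–Claisen rearrangement of a bridged nine-membered allylic lactone (C19 ester on the C12 oxygen, exocyclic C13=C14). It closes ring D and sets both quaternary carbons.
3. The lactone comes from an ester tether between a ring-E allylic alcohol (fragment 1) and a C5–C6/C19–C23 acid (fragment 2), ring-closing metathesis at C7=C8 and diimide reduction.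
4. Fragment 1: nickel-catalysed alkylative ynal cyclisation (ring E with the stereodefined C13=C14 alkene), C9 from a copper-catalysed allylic alkylation. Fragment 2: iridium-catalysed allylic alkylation of dimethyl malonate (C6), then Michael addition to but-3-en-2-one.
5. After the key step: lactone ring F (C17/C19), ring B (N4=C24), ring C (Mannich at C22), ring A (formaldehyde Mannich at C2), and the C2 methyl last. Ring order: E, D, F, B, C, A.

Key step: step 18

Remark: atoms are numbered in target-SMILES order without the two carbonyl oxygens (N4, O18, C23 ketone, C24 aminomethine). Lactone 29 is carried as both C20 epimers because step 18 planarises C20. The C2 methyl of the target lies on the concave face of ring A (syn to C21 and C5), which an equilibrating Mannich closure cannot be relied on to give, so the side chain is a methyl ketone and C2 is set last by hydrogenation from the open face.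

**Route**

Step 1
Reactants: 1 (E)-3-iodoprop-2-en-1-ol; 2 4-methoxybenzyl propargyl ether
Product: 3 (E)-enynol
Conditions: PdCl2(PPh3)2 (2 mol%), CuI (4 mol%), Et3N, THF, rt
Reagents that add atoms: none
Why: Sonogashira coupling of a vinyl iodide with a terminal alkyne keeps the (E)-geometry and tolerates the free allylic alcohol.

Step 2
Reactants: 3 (E)-enynol
Product: 4 (E)-enyne allylic chloride
Conditions: PPh3, CCl4, CH2Cl2, 0 °C to rt
Reagents that add atoms: carbon tetrachloride, ClC(Cl)(Cl)Cl
Why: Appel chlorination of the primary allylic alcohol (SN2 displacement of the oxyphosphonium group) leaves the enyne and the benzylic ether untouched.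

Step 3
Reactants: 4 (E)-enyne allylic chloride; 5 [2-(1,3-dioxolan-2-yl)ethyl]magnesium bromide
Product: 6 skipped enyne acetal
Conditions: copper thiophene-2-carboxylate CuO2C(C4H3S) (3 mol%), chiral BINOL-based phosphoramidite ligand (enantiomer chosen to give (S)-6), CH2Cl2, −78 °C, slow addition of 5
Reagents that add atoms: none
Why: Copper-catalysed asymmetric allylic alkylation of an enyne chloride with a Grignard reagent, in which the alkylcopper species attacks the γ-carbon (SN2′) under control of the chiral ligand and so sets C9 (S).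

Step 4
Reactants: 6 skipped enyne acetal
Product: 7 ynal
Conditions: 2 M HCl, THF, 40 °C
Reagents that add atoms: water, O
Why: Acid hydrolysis of the dioxolane acetal frees the C12 aldehyde, while the 4-methoxybenzyl ether and the C9 centre are stable to dilute aqueous acid.

Step 5
Reactants: 7 ynal; 8 (3-bromopropoxy)(tert-butyl)dimethylsilane
Product: 11 2-alkylidene-3-vinylcyclopentanol (both C12 epimers), via Grignard reagent 9 (not isolated), via dialkylzinc 10 (not isolated)
Conditions: 8, Mg, THF; ZnCl2 (0.5 equiv), 0 °C; then 7, Ni(cod)2 (10 mol%), THF, 0 °C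
Reagents that add atoms: none
Why: Nickel-catalysed alkylative cyclisation of an ynal with an organozinc (Montgomery cyclisation): oxidative cyclisation at zerovalent nickel gives an oxanickelacycle with nickel on C14 cis to C12, so transmetalation and reductive elimination place the C15–C17 chain cis to C12 and leave C24 cis to C9, while C12 forms as an epimer mixture that steps 6 and 7 converge.

Step 6
Reactants: 11 2-alkylidene-3-vinylcyclopentanol
Product: 12 enone
Conditions: Dess–Martin periodinane, NaHCO3, CH2Cl2, 0 °C to rt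
Reagents that add atoms: none
Why: Dess–Martin oxidation converts both C12 epimers into one enone under buffered conditions that neither epimerise the doubly allylic C9 nor isomerise the tetrasubstituted alkene.

Step 7
Reactants: 12 enone
Product: 13 cis-allylic alcohol (fragment 1)
Conditions: NaBH4, CeCl3·7H2O, MeOH, −78 °C
Reagents that add atoms: none
Why: Luche 1,2-reduction in which allylic strain with C24 holds the C9 vinyl group pseudoaxial, so hydride adds to C12 from the opposite face and the hydroxyl ends cis to the vinyl group ((S)-C12).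

Step 8
Reactants: 14 tert-butyl (4-methoxybenzyl)carbamate; 15 methyl (E)-4-bromobut-2-enoate
Product: 16 N-allylated carbamate ester
Conditions: NaH, DMF, 0 °C
Reagents that add atoms: none
Why: N-alkylation (SN2) of the sodium carbamate at the allylic bromide with retention of the (E)-alkene.

Step 9
Reactants: 16 N-allylated carbamate ester
Product: 17 (E)-allylic alcohol
Conditions: iBu2AlH (2.2 equiv), CH2Cl2, −78 °C
Reagents that add atoms: none
Why: 1,2-Reduction of the enoate by iBu2AlH gives the (E)-allylic alcohol and leaves the tert-butyl carbamate intact at low temperature.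

Step 10
Reactants: 17 (E)-allylic alcohol
Product: 18 allylic methyl carbonate
Conditions: ClCO2Me, pyridine, CH2Cl2, 0 °C
Reagents that add atoms: methyl chloroformate, COC(=O)Cl
Why: O-acylation gives the carbonate leaving group needed for the allylic substitution.

Step 11
Reactants: 18 allylic methyl carbonate; 19 dimethyl malonate
Product: 20 branched allyl malonate
Conditions: [Ir(cod)Cl]2 (2 mol%), chiral phosphoramidite ligand (4 mol%, enantiomer chosen to give (S)-20), 1,5,7-triazabicyclo[4.4.0]dec-5-ene (8 mol%), THF, rt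
Reagents that add atoms: none
Why: Iridium-catalysed asymmetric allylic alkylation in which the malonate attacks the substituted terminus of the allyliridium complex, giving the branched product and setting C6 (S) by catalyst control.

Step 12
Reactants: 20 branched allyl malonate; 21 but-3-en-2-one
Product: 22 keto malonate
Conditions: DBU (0.2 equiv), MeCN, rt
Reagents that add atoms: none
Why: Base-catalysed Michael addition of the tertiary malonate builds C20 with its C21–C23 chain, and C20 is not yet stereogenic.

Step 13
Reactants: 22 keto malonate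
Product: 23 ketal malonate
Conditions: ethylene glycol, pyridinium p-toluenesulfonate, benzene, reflux (Dean–Stark)
Reagents that add atoms: ethane-1,2-diol, OCCO
Why: Ketalisation protects the C23 ketone against the amide base of step 18 and the hydride of step 19.

Step 14
Reactants: 23 ketal malonate
Product: 25 pentenoic acid (fragment 2; both C20 epimers), via malonic acid 24 (not isolated)
Conditions: KOH, MeOH/H2O, 70 °C; 1 M HCl to pH 4 at 0 °C; pyridine, 110 °C
Reagents that add atoms: potassium hydroxide, [K+].[OH-]
Why: Saponification and thermal decarboxylation of the malonic acid leave the C19 acid, and C20 forms as both epimers, which is accepted because step 18 planarises this carbon.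

Step 15
Reactants: 13 cis-allylic alcohol; 25 pentenoic acid
Product: 27 diene ester, via mixed anhydride 26 (not isolated)
Conditions: 2,4,6-trichlorobenzoyl chloride, Et3N, THF, rt; then 13, DMAP, toluene, rt
Reagents that add atoms: none
Why: Yamaguchi esterification acylates the hindered C12 hydroxyl with retention, and the fully substituted nitrogen cannot close a lactam on the activated acid.

Step 16
Reactants: 27 diene ester
Product: 28 bridged unsaturated nine-membered lactone
Conditions: second-generation Hoveyda–Grubbs catalyst (10 mol%), toluene (1 mM), 80 °C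
Reagents that add atoms: none
Why: Ring-closing metathesis of the two vinyl groups, which the cis-1,3 substitution of the cyclopentane holds on one face, forms C7=C8 as the (Z)-alkene of the nine-membered lactone, and the tetrasubstituted C13=C14 bond does not take part.

Step 17
Reactants: 28 bridged unsaturated nine-membered lactone
Product: 29 bridged nine-membered allylic lactone
Conditions: 2-nitrobenzenesulfonylhydrazide, Et3N, CH2Cl2, rt
Reagents that add atoms: none
Why: Diimide reduction saturates the strained cis-disubstituted C7=C8 bond and leaves the tetrasubstituted alkene of the allylic ester and the benzylic groups untouched.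

Step 18
Reactants: 29 bridged nine-membered allylic lactone
Product: 32 ring D/E carboxylic acid, via silyl ketene acetal 30 (not isolated), via trimethylsilyl ester 31 (not isolated)
Conditions: LiN(iPr)2, Me3SiCl/Et3N, THF, −78 °C to rt; toluene, 90 °C; H2O/THF, rt
Reagents that add atoms: none
Why: LiN(iPr)2 removes H20 and Me3SiCl traps the enolate as silyl ketene acetal 30, whose C19=C20 bond is held in the nine-membered ring with C6 cis to the ring oxygen; on warming, a concerted suprafacial [3,3] shift joins C20 to C14 as the C12–O bond breaks and the alkene moves to C12=C13. The closest known reaction type is the Ireland–Claisen rearrangement of lactone silyl ketene acetals with ring contraction. Ring D closes by this sigmatropic contraction of the nine-membered lactone onto its exocyclic alkene (nine to seven), not by a polar cyclisation, and formation of the silyl carboxylate drives the bond between two fully substituted carbons. C14: C20 is delivered to the alkene face that carries the C12 oxygen, which is the face syn to C8 on ring E, and the fixed (E)-geometry of C13=C14 (C24 on the C9 side, C15 on the C12 side) then gives (R)-C14. C20: in the bridged transition state C19 is tied to the C12 flank by the breaking C–O bond and C6 to the C9 flank by the C7–C8 tether, so C21 must point outward and the six-atom array is chair-like (a boat would put C6 out of reach of C8), which gives (R)-C20 from either C20 epimer of 29. The selectivity needed (alkene face and chair against boat) is thus enforced by the cis-1,3 bridge across the cyclopentane; what stays uncertain is the rate of enolisation and of a shift that creates two adjacent quaternary carbons.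

Step 19
Reactants: 32 ring D/E carboxylic acid
Product: 33 neopentyl C19 alcohol
Conditions: LiAlH4, THF, 0 °C to rt
Reagents that add atoms: none
Why: Hydride reduction of the carboxylic acid gives the C19 primary alcohol while carbamate, ketal, silyl ether and alkene are inert at this temperature.

Step 20
Reactants: 33 neopentyl C19 alcohol
Product: 34 C17/C19 diol
Conditions: n-Bu4NF, THF, rt
Reagents that add atoms: none
Why: Fluoride cleavage of the primary silyl ether frees the C17 hydroxyl.

Step 21
Reactants: 34 C17/C19 diol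
Product: 36 seven-membered lactone, via lactol 35 (not isolated)
Conditions: TEMPO (20 mol%), PhI(OAc)2, CH2Cl2, rt
Reagents that add atoms: none
Why: Oxoammonium oxidative lactonisation in which the unhindered C17 alcohol is oxidised first, the neopentyl C19 hydroxyl (slow to oxidise between two quaternary carbons) closes the lactol, and the lactol is oxidised to the lactone with C17 as carbonyl.

Step 22
Reactants: 36 seven-membered lactone
Product: 37 hydroxy keto carbamate
Conditions: (NH4)2Ce(NO3)6, MeCN/H2O (4:1), 0 °C to rt; then 1 M HCl, THF, rt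
Reagents that add atoms: water, O
Why: Single-electron oxidation of both anisyl rings by (NH4)2Ce(NO3)6 cleaves the 4-methoxybenzyl ether at O24 and the 4-methoxybenzyl group on the carbamate nitrogen, and the acidic aqueous medium hydrolyses the dioxolane to the methyl ketone.

Step 23
Reactants: 37 hydroxy keto carbamate
Product: 38 keto aldehyde carbamate
Conditions: Dess–Martin periodinane, NaHCO3, CH2Cl2, rt
Reagents that add atoms: none
Why: Dess–Martin oxidation of the neopentyl C24 alcohol gives an aldehyde that has no α-hydrogen and cannot enolise.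

Step 24
Reactants: 38 keto aldehyde carbamate
Product: 41 pentacyclic amino ketone, via amino aldehyde 39 (not isolated), via cyclic imine 40 (not isolated)
Conditions: CF3CO2H/CH2Cl2 (1:4), 0 °C to rt; concentrate; AcOH, MeOH, 50 °C; aq. NaHCO3
Reagents that add atoms: none
Why: Acidolysis of the Boc group, condensation of N4 with the C24 aldehyde to the six-membered cyclic iminium ion (ring B) and intramolecular Mannich attack of the ketone enol through C22 (5-exo-trig, ring C); the C21–C22 tether reaches only the iminium face syn to C21, which fixes C24 (S), and the epimerisable C22 converges in step 25.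

Step 25
Reactants: 41 pentacyclic amino ketone
Product: 42 hexacyclic ketone without the C2 methyl
Conditions: 37% aq. CH2O, AcOH, MeOH, 50 °C
Reagents that add atoms: formaldehyde, C=O
Why: Mannich reaction in which N4 and formaldehyde give the N-methyleneiminium ion and the methyl-ketone enol attacks it through C2 (6-endo-trig) to close ring A; only the C22 epimer with the acyl group on the N4 side can cyclise, and C22 equilibrates through its enol to (S).

Step 26
Reactants: 42 hexacyclic ketone without the C2 methyl
Product: 43 C2-methylidene ketone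
Conditions: (CH2O)n, iPr2NH·CF3CO2H, THF, 65 °C
Reagents that add atoms: formaldehyde (from paraformaldehyde), C=O
Why: Amine-salt-mediated α-methylenation (Mannich condensation, then elimination) at C2, the only α-carbon of the ketone that carries two hydrogens.

Step 27
Reactants: 43 C2-methylidene ketone
Product: 44 target CNP0292775.1
Conditions: H2 (1 atm), RhCl(PPh3)3 (10 mol%), benzene, rt
Reagents that add atoms: none
Why: Homogeneous hydrogenation of the 1,1-disubstituted enone, in which hydrogen reaches C2 only from the open face of ring A because the other face carries the axial C5 and C21 bonds of the cage, so the new methyl ends syn to C21 ((R)-C2), and the hindered trisubstituted C12=C13 alkene is not reduced by this catalyst.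

**Compound list**

1 | (E)-3-iodoprop-2-en-1-ol | OC/C=C/I | starting material
2 | 1-methoxy-4-[(prop-2-yn-1-yloxy)methyl]benzene | C#CCOCc1ccc(OC)cc1 | starting material
3 | (E)-6-[(4-methoxybenzyl)oxy]hex-2-en-4-yn-1-ol | OC/C=C/C#CCOCc1ccc(OC)cc1 | intermediate
4 | (E)-1-chloro-6-[(4-methoxybenzyl)oxy]hex-2-en-4-yne | ClC/C=C/C#CCOCc1ccc(OC)cc1 | intermediate
5 | [2-(1,3-dioxolan-2-yl)ethyl]magnesium bromide | Br[Mg]CCC1OCCO1 | starting material
6 | 2-{(3S)-3-ethenyl-6-[(4-methoxybenzyl)oxy]hex-4-yn-1-yl}-1,3-dioxolane | C=C[C@H](CCC1OCCO1)C#CCOCc2ccc(OC)cc2 | intermediate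
7 | (4S)-4-ethenyl-7-[(4-methoxybenzyl)oxy]hept-5-ynal | O=CCC[C@@H](C=C)C#CCOCc1ccc(OC)cc1 | intermediate
8 | (3-bromopropoxy)(tert-butyl)dimethylsilane | BrCCCO[Si](C)(C)C(C)(C)C | starting material
9 | {3-[(tert-butyldimethylsilyl)oxy]propyl}magnesium bromide | Br[Mg]CCCO[Si](C)(C)C(C)(C)C | intermediate
10 | bis{3-[(tert-butyldimethylsilyl)oxy]propyl}zinc | CC(C)(C)[Si](C)(C)OCCC[Zn]CCCO[Si](C)(C)C(C)(C)C | intermediate
11 | (2E,3S)-2-{5-[(tert-butyldimethylsilyl)oxy]-1-[(4-methoxybenzyl)oxy]pentan-2-ylidene}-3-ethenylcyclopentan-1-ol, both C1 (= C12) epimers | OC1CC[C@@H](C=C)/C1=C(/CCCO[Si](C)(C)C(C)(C)C)COCc2ccc(OC)cc2 | intermediate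
12 | (2E,3S)-2-{5-[(tert-butyldimethylsilyl)oxy]-1-[(4-methoxybenzyl)oxy]pentan-2-ylidene}-3-ethenylcyclopentan-1-one | O=C1CC[C@@H](C=C)/C1=C(/CCCO[Si](C)(C)C(C)(C)C)COCc2ccc(OC)cc2 | intermediate
13 | (1S,2E,3S)-2-{5-[(tert-butyldimethylsilyl)oxy]-1-[(4-methoxybenzyl)oxy]pentan-2-ylidene}-3-ethenylcyclopentan-1-ol | O[C@H]1CC[C@@H](C=C)/C1=C(/CCCO[Si](C)(C)C(C)(C)C)COCc2ccc(OC)cc2 | intermediate
14 | tert-butyl (4-methoxybenzyl)carbamate | COc1ccc(CNC(=O)OC(C)(C)C)cc1 | starting material
15 | methyl (E)-4-bromobut-2-enoate | COC(=O)/C=C/CBr | starting material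
16 | methyl (E)-4-[(tert-butoxycarbonyl)(4-methoxybenzyl)amino]but-2-enoate | COC(=O)/C=C/CN(Cc1ccc(OC)cc1)C(=O)OC(C)(C)C | intermediate
17 | tert-butyl [(E)-4-hydroxybut-2-en-1-yl](4-methoxybenzyl)carbamate | OC/C=C/CN(Cc1ccc(OC)cc1)C(=O)OC(C)(C)C | intermediate
18 | (E)-4-[(tert-butoxycarbonyl)(4-methoxybenzyl)amino]but-2-en-1-yl methyl carbonate | COC(=O)OC/C=C/CN(Cc1ccc(OC)cc1)C(=O)OC(C)(C)C | intermediate
19 | dimethyl malonate | COC(=O)CC(=O)OC | starting material
20 | dimethyl 2-{(2S)-1-[(tert-butoxycarbonyl)(4-methoxybenzyl)amino]but-3-en-2-yl}malonate | COC(=O)C(C(=O)OC)[C@H](C=C)CN(Cc1ccc(OC)cc1)C(=O)OC(C)(C)C | intermediate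
21 | but-3-en-2-one | CC(=O)C=C | starting material
22 | dimethyl 2-{(2S)-1-[(tert-butoxycarbonyl)(4-methoxybenzyl)amino]but-3-en-2-yl}-2-(3-oxobutyl)malonate | COC(=O)C(CCC(C)=O)(C(=O)OC)[C@H](C=C)CN(Cc1ccc(OC)cc1)C(=O)OC(C)(C)C | intermediate
23 | dimethyl 2-{(2S)-1-[(tert-butoxycarbonyl)(4-methoxybenzyl)amino]but-3-en-2-yl}-2-[2-(2-methyl-1,3-dioxolan-2-yl)ethyl]malonate | COC(=O)C(CCC1(C)OCCO1)(C(=O)OC)[C@H](C=C)CN(Cc2ccc(OC)cc2)C(=O)OC(C)(C)C | intermediate
24 | malonic acid corresponding to 23 | OC(=O)C(CCC1(C)OCCO1)(C(O)=O)[C@H](C=C)CN(Cc2ccc(OC)cc2)C(=O)OC(C)(C)C | intermediate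
25 | (3S)-3-{[(tert-butoxycarbonyl)(4-methoxybenzyl)amino]methyl}-2-[2-(2-methyl-1,3-dioxolan-2-yl)ethyl]pent-4-enoic acid, both C2 (= C20) epimers | OC(=O)C(CCC1(C)OCCO1)[C@H](C=C)CN(Cc2ccc(OC)cc2)C(=O)OC(C)(C)C | intermediate
26 | mixed anhydride of 25 with 2,4,6-trichlorobenzoic acid | O=C(OC(=O)c1c(Cl)cc(Cl)cc1Cl)C(CCC2(C)OCCO2)[C@H](C=C)CN(Cc3ccc(OC)cc3)C(=O)OC(C)(C)C | intermediate
27 | diene ester: ester of alcohol 13 (through O on C12, configuration retained) with acid 25, both C20 epimers | O=C(O[C@H]1CC[C@@H](C=C)/C1=C(/CCCO[Si](C)(C)C(C)(C)C)COCc2ccc(OC)cc2)C(CCC3(C)OCCO3)[C@H](C=C)CN(Cc4ccc(OC)cc4)C(=O)OC(C)(C)C | intermediate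
28 | bridged unsaturated lactone: nine-membered ring C19(=O)–O–C12–C13–C9–C8=C7–C6–C20 with (Z)-C7=C8 and (E)-C13=C14; C6, C9, C12 as in 27; both C20 epimers | O=C1O[C@H]2CC[C@@H](/C=C\[C@H](CN(Cc3ccc(OC)cc3)C(=O)OC(C)(C)C)C1CCC4(C)OCCO4)/C2=C(/CCCO[Si](C)(C)C(C)(C)C)COCc5ccc(OC)cc5 | intermediate
29 | bridged nine-membered allylic lactone (precursor of the key step): ring C19(=O)–O–C12–C13–C9–C8–C7–C6–C20; (E)-C13=C14 with CH2O-PMB (C24) cis to C9 and the silyloxypropyl chain cis to C12; O12 cis to C8 on ring E; C6 S; both C20 epimers | O=C1O[C@H]2CC[C@@H](CC[C@H](CN(Cc3ccc(OC)cc3)C(=O)OC(C)(C)C)C1CCC4(C)OCCO4)/C2=C(/CCCO[Si](C)(C)C(C)(C)C)COCc5ccc(OC)cc5 | intermediate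
30 | trimethylsilyl ketene acetal of 29 (C19=C20 in the ring, C6 cis to the ring oxygen) | C[Si](C)(C)O/C1=C(\CCC3(C)OCCO3)[C@@H](CN(Cc4ccc(OC)cc4)C(=O)OC(C)(C)C)CC[C@@H]2CC[C@H](O1)/C2=C(\CCCO[Si](C)(C)C(C)(C)C)COCc5ccc(OC)cc5 | intermediate
31 | trimethylsilyl ester of 32 | C[Si](C)(C)OC(=O)[C@]1(CCC2(C)OCCO2)[C@@H](CN(Cc2ccc(OC)cc2)C(=O)OC(C)(C)C)CC[C@@H]2CCC=C2[C@@]1(CCCO[Si](C)(C)C(C)(C)C)COCc1ccc(OC)cc1 | intermediate
32 | ring D/E carboxylic acid (product of the key step): cycloheptane ring D fused to cyclopentene ring E (C12=C13); C6 S, C9 S, C14 R, C20 R | OC(=O)[C@]1(CCC2(C)OCCO2)[C@@H](CN(Cc2ccc(OC)cc2)C(=O)OC(C)(C)C)CC[C@@H]2CCC=C2[C@@]1(CCCO[Si](C)(C)C(C)(C)C)COCc1ccc(OC)cc1 | intermediate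
33 | C19 primary alcohol from 32 | OC[C@]1(CCC2(C)OCCO2)[C@@H](CN(Cc2ccc(OC)cc2)C(=O)OC(C)(C)C)CC[C@@H]2CCC=C2[C@@]1(CCCO[Si](C)(C)C(C)(C)C)COCc1ccc(OC)cc1 | intermediate
34 | C17/C19 diol | OC[C@]1(CCC2(C)OCCO2)[C@@H](CN(Cc2ccc(OC)cc2)C(=O)OC(C)(C)C)CC[C@@H]2CCC=C2[C@@]1(CCCO)COCc1ccc(OC)cc1 | intermediate
35 | seven-membered lactol (C17 hemiacetal with O on C19) | OC1CC[C@@]2(COCc3ccc(OC)cc3)C4=CCC[C@H]4CC[C@H](CN(Cc5ccc(OC)cc5)C(=O)OC(C)(C)C)[C@@]2(CCC6(C)OCCO6)CO1 | intermediate
36 | seven-membered lactone (ring F) with N(PMB)Boc, O24-PMB and ketal | O=C1CC[C@@]2(COCc3ccc(OC)cc3)C4=CCC[C@H]4CC[C@H](CN(Cc5ccc(OC)cc5)C(=O)OC(C)(C)C)[C@@]2(CCC6(C)OCCO6)CO1 | intermediate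
37 | hydroxy keto carbamate (C24 alcohol, C23 methyl ketone, NHBoc) | O=C1CC[C@@]2(CO)C4=CCC[C@H]4CC[C@H](CNC(=O)OC(C)(C)C)[C@@]2(CCC(C)=O)CO1 | intermediate
38 | keto aldehyde carbamate (C24 aldehyde) | O=C1CC[C@@]2(C=O)C4=CCC[C@H]4CC[C@H](CNC(=O)OC(C)(C)C)[C@@]2(CCC(C)=O)CO1 | intermediate
39 | amino aldehyde (primary amine on C5) | O=C1CC[C@@]2(C=O)C4=CCC[C@H]4CC[C@H](CN)[C@@]2(CCC(C)=O)CO1 | intermediate
40 | cyclic imine N4=C24 (ring B) | O=C1CC[C@@]2(C=NC3)C4=CCC[C@H]4CC[C@H]3[C@@]2(CCC(C)=O)CO1 | intermediate
41 | pentacyclic amino ketone (rings B, C, D, E, F; N4–H; acetyl group on C22, drawn as the epimer that closes ring A) | N2C[C@H]3CC[C@@H]4CCC=C4[C@]45CCC(=O)OC[C@]34C[C@H](C(C)=O)[C@H]25 | intermediate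
42 | hexacyclic ketone without the C2 methyl (C2 = CH2) | C1CN2C[C@H]3CC[C@@H]4CCC=C4[C@]45CCC(=O)OC[C@]34C[C@H](C1=O)[C@H]25 | intermediate
43 | C2-methylidene ketone | C=C1CN2C[C@H]3CC[C@@H]4CCC=C4[C@]45CCC(=O)OC[C@]34C[C@H](C1=O)[C@H]25 | intermediate
44 | CNP0292775.1 (C2 R, C6 S, C9 S, C14 R, C20 R, C22 S, C24 S) | C[C@@H]1CN2C[C@H]3CC[C@@H]4CCC=C4[C@]45CCC(=O)OC[C@]34C[C@H](C1=O)[C@H]25 | target

**Step count and risks**

Total: 27 steps. Longest linear sequence: 20 steps (steps 1–7, then 15–27; the sequence 8–14, then 15–27 is equally long).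

Step 18 (key step). The hindered C20–H of the bridged lactone may resist deprotonation, or the silyl ketene acetal may decompose before the slow shift that joins two fully substituted carbons. Fallback: carry out the sigmatropic step before the ring closure. It sets out from diene ester 27. Ireland–Claisen rearrangement of this open-chain ester (KN(SiMe3)2, Me3SiCl, toluene, −78 to 80 °C, aqueous work-up) should give the divinyl acid F1, in which C14 is again fixed by the alkene geometry and the C12–O face. Ring-closing metathesis (second-generation Hoveyda–Grubbs catalyst, CH2Cl2, 40 °C) then closes the unstrained cycloheptene of ring D to give the cycloheptene acid F2. Diimide reduction of C7=C8 brings the route back to acid 32. In this order C20 rests on the enolate geometry of an α-branched ester, so its epimers would have to be separated at F2.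

Step 16. Intermolecular metathesis (oligomer formation) may outrun closure of the strained nine-membered ring, or only one C20 epimer may cyclise. Fallback: join the fragments at C7=C8 first and close the ring at the ester bond. It sets out from alcohol 13 and acid 25. Cross-metathesis (second-generation Hoveyda–Grubbs catalyst, excess 25, CH2Cl2, 40 °C) should give the (E)-hydroxy acid F3. Diimide reduction gives the saturated seco acid F4. Yamaguchi macrolactonisation under high dilution (2,4,6-trichlorobenzoyl chloride, Et3N, then DMAP, toluene, 80 °C) returns to lactone 29.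

Step 22. The 4-methoxybenzyl group on the carbamate nitrogen may be cleaved only slowly, so that oxidation of the alkene or of the freed alcohol competes. Fallback: remove only the ether group oxidatively and carry the N-benzyl group through ring formation. It sets out from lactone 36. DDQ (CH2Cl2/pH 7 buffer) should give the C24 alcohol F5 with carbamate and ketal intact, and Dess–Martin oxidation gives the aldehyde F6. CF3CO2H/H2O removes Boc and ketal; the secondary amine closes ring B as an N-benzyliminium ion, which undergoes the same Mannich attack by C22 to give the N-(4-methoxybenzyl) amine F7. N-Dealkylation with 1-chloroethyl chloroformate (ClCH2CH2Cl, reflux) and methanolysis of the resulting carbamate return to amino ketone 41.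

**Further compounds**

F1 | step 18 | divinyl acid from open-chain Ireland–Claisen rearrangement of 27 (C14 and C20 quaternary; vinyl groups on C6 and C9) | OC(=O)[C@](CCC1(C)OCCO1)([C@H](C=C)CN(Cc2ccc(OC)cc2)C(=O)OC(C)(C)C)[C@](CCCO[Si](C)(C)C(C)(C)C)(COCc3ccc(OC)cc3)C4=CCC[C@H]4C=C
F2 | step 18 | cycloheptene acid (ring D with C7=C8) | OC(=O)[C@]1(CCC2(C)OCCO2)[C@@H](CN(Cc2ccc(OC)cc2)C(=O)OC(C)(C)C)C=C[C@@H]2CCC=C2[C@@]1(CCCO[Si](C)(C)C(C)(C)C)COCc1ccc(OC)cc1
F3 | step 16 | (E)-hydroxy acid from cross-metathesis of 13 and 25 | OC(=O)C(CCC1(C)OCCO1)[C@@H](CN(Cc2ccc(OC)cc2)C(=O)OC(C)(C)C)/C=C/[C@@H]3CC[C@H](O)/C3=C(\CCCO[Si](C)(C)C(C)(C)C)COCc4ccc(OC)cc4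
F4 | step 16 | saturated seco acid | OC(=O)C(CCC1(C)OCCO1)[C@@H](CN(Cc2ccc(OC)cc2)C(=O)OC(C)(C)C)CC[C@@H]3CC[C@H](O)/C3=C(\CCCO[Si](C)(C)C(C)(C)C)COCc4ccc(OC)cc4
F5 | step 22 | C24 alcohol with N(PMB)Boc and ketal intact | O=C1CC[C@@]2(CO)C4=CCC[C@H]4CC[C@H](CN(Cc5ccc(OC)cc5)C(=O)OC(C)(C)C)[C@@]2(CCC6(C)OCCO6)CO1
F6 | step 22 | C24 aldehyde with N(PMB)Boc and ketal intact | O=C1CC[C@@]2(C=O)C4=CCC[C@H]4CC[C@H](CN(Cc5ccc(OC)cc5)C(=O)OC(C)(C)C)[C@@]2(CCC6(C)OCCO6)CO1
F7 | step 22 | N-(4-methoxybenzyl) pentacyclic amino ketone | COc1ccc(CN2C[C@H]3CC[C@@H]4CCC=C4[C@]45CCC(=O)OC[C@]34C[C@H](C(C)=O)[C@H]25)cc1
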